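A direct plan would cut the depside ester. 2,4-Dimethoxy-6-methylbenzoic acid A1 would be ethylated at its benzylic methyl through the dianion to give 2,4-dimethoxy-6-propylbenzoic acid A2. A2 would be converted into 2,4-dimethoxy-6-propylbenzoyl chloride A3, and A3 would acylate the 4-hydroxyl of olivetolic acid A4 (identical with compound 3 below), giving the target. Its weakest steps would be:
- the ester-forming acylation, because the carbonyl of A3 is flanked by OMe and propyl, so addition–elimination there would be slow;
- the site selection on A4, because the carboxyl and the 2-hydroxyl would compete unless masked in the flask;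
- the benzylic lithiation–ethylation of A1, because it would need two equivalents of strong base at low temperature and could over-alkylate.

The route would not join two finished arenes. The depside ester would be made first, on the unhindered acid 5, and ring A then built around that ester carbonyl: its C1'(carbonyl)–C6'(propyl) edge maps onto a hex-2-ynoate and its C2'–C5' segment with both methoxy groups onto 1,3-dimethoxycyclohexa-1,3-diene. An Alder–Rickert sequence ([4+2] cycloaddition, then loss of ethylene) would form C1'–C2' and C5'–C6' and fix the 2,4-dimethoxy-6-propyl pattern in one operation. Acylation by a di-ortho-substituted aroyl donor and benzylic lithiation–alkylation would have no counterpart; the propyl group would arrive with the alkyne, and a benzyl ester chelating the 2-hydroxyl would settle site selection.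

Key step: step 4

Assumption: the target is achiral, so no stereocentre has to be set; primed locants refer to the acyl ring (ring A, C1' bearing the ester carbonyl), unprimed ones to the salicylate ring (ring B).

Step 1
Reactants: 1 1,3-dimethoxybenzene
Product: 2 1,5-dimethoxycyclohexa-1,4-diene
Conditions: Li (2.5 equiv), NH3 (l)/THF, tBuOH (2.5 equiv), −78 to −33 °C; H2O quench; pentane extraction, distillation under reduced pressure
Reagents that add atoms: none
Why: Birch reduction, in which electron transfer and protonation at the positions ortho and meta to the methoxy groups leave both OMe-bearing carbons sp2 and should give the 2,5-dihydroarene as a non-conjugated bis(enol ether); no stereocentre is formed.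

Step 2
Reactants: 3 olivetolic acid (2,4-dihydroxy-6-pentylbenzoic acid)
Product: 4 benzyl 2,4-dihydroxy-6-pentylbenzoate
Conditions: BnBr (1.05 equiv), KHCO3 (1.2 equiv), DMF, rt
Reagents that add atoms: benzyl bromide, BrCc1ccccc1
Why: SN2 O-alkylation of the carboxylate, in which hydrogencarbonate should deprotonate only the carboxylic acid and not the phenols, while room temperature avoids decarboxylation of the β-resorcylic acid.

Step 3
Reactants: 4 benzyl 2,4-dihydroxy-6-pentylbenzoate; 5 hex-2-ynoic acid
Product: 7 benzyl 4-(hex-2-ynoyloxy)-2-hydroxy-6-pentylbenzoate, via N,N'-dicyclohexyl-O-(hex-2-ynoyl)isourea 6 (not isolated)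
Conditions: 5 (1.1 equiv), DCC (1.1 equiv), DMAP (5 mol%), CH2Cl2, 0 °C to rt
Reagents that add atoms: none
Why: Steglich esterification, in which the 2-hydroxyl is held in a hydrogen bond to the neighbouring benzyl ester carbonyl and is flanked by it, so the unhindered ynoyl group should be transferred to the free 4-hydroxyl and the depside ester bond is made before any ortho substituent exists on the acyl side.

Step 4
Reactants: 7 benzyl 4-(hex-2-ynoyloxy)-2-hydroxy-6-pentylbenzoate; 2 1,5-dimethoxycyclohexa-1,4-diene
Product: 10 benzyl 4-[(2,4-dimethoxy-6-propylbenzoyl)oxy]-2-hydroxy-6-pentylbenzoate, via 1,3-dimethoxycyclohexa-1,3-diene 8 (not isolated), via bicyclo[2.2.2]octadiene cycloadduct 9 (not isolated)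
Conditions: 2 (3 equiv), dichloromaleic anhydride (2 mol%), 1,2-dichlorobenzene, Ar, 130 °C then 185 °C (ethylene vented)
Reagents that add atoms: none
Why: Alder–Rickert reaction (Diels–Alder cycloaddition, then retro-Diels–Alder loss of ethylene), the reaction type known for alkyl alk-2-ynoates and 1,5-dimethoxycyclohexa-1,4-diene: 2 is conjugated in the flask to 8, whose electron-rich diene adds across the electron-poor triple bond of 7 to give 9, and 9 should extrude its CH2–CH2 bridge on further heating because an arene is gained. Ring A, a six-membered carbocycle, is closed by an intermolecular [4+2] cycloaddition that forms C1'–C2' and C5'–C6'. Regiochemistry is the selectivity the step needs: both methoxy groups raise the HOMO coefficient at C4 of 8, which should bond to C3 of the ynoate (largest LUMO coefficient), so that C1–OMe of 8 ends ortho, C3–OMe para and the propyl group ortho to the ester carbon. The two bridgehead stereocentres of racemic 9 are lost with ethylene, so no stereocentre has to be controlled. The ester carbonyl is not attacked in this step, so the crowding by two ortho substituents arises only after the ester exists, and the chelated phenol, the benzyl ester and the aryl ester are expected to tolerate neutral heating.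

Step 5
Reactants: 10 benzyl 4-[(2,4-dimethoxy-6-propylbenzoyl)oxy]-2-hydroxy-6-pentylbenzoate
Product: 11 4-[(2,4-dimethoxy-6-propylbenzoyl)oxy]-2-hydroxy-6-pentylbenzoic acid
Conditions: H2 (1 atm), Pd/C (10 wt% Pd), EtOAc, rt
Reagents that add atoms: none
Why: Hydrogenolysis of the benzyl ester over Pd/C under neutral conditions at room temperature, under which the aryl ester, the aryl methyl ethers and both arenes should be inert and the β-resorcylic acid should not decarboxylate.

Compound list
1 | 1,3-dimethoxybenzene | COc1cccc(OC)c1 | starting material
2 | 1,5-dimethoxycyclohexa-1,4-diene | COC1=CCC=C(OC)C1 | intermediate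
3 | olivetolic acid (2,4-dihydroxy-6-pentylbenzoic acid) | CCCCCc1cc(O)cc(O)c1C(=O)O | starting material
4 | benzyl 2,4-dihydroxy-6-pentylbenzoate | CCCCCc1cc(O)cc(O)c1C(=O)OCc1ccccc1 | intermediate
5 | hex-2-ynoic acid | CCCC#CC(=O)O | starting material
6 | N,N'-dicyclohexyl-O-(hex-2-ynoyl)isourea | CCCC#CC(=O)OC(=NC1CCCCC1)NC1CCCCC1 | intermediate
7 | benzyl 4-(hex-2-ynoyloxy)-2-hydroxy-6-pentylbenzoate | CCCC#CC(=O)Oc1cc(O)c(C(=O)OCc2ccccc2)c(CCCCC)c1 | intermediate
8 | 1,3-dimethoxycyclohexa-1,3-diene | COC1=CC(OC)=CCC1 | intermediate
9 | benzyl 4-[(1,5-dimethoxy-3-propylbicyclo[2.2.2]octa-2,5-dien-2-yl)carbonyloxy]-2-hydroxy-6-pentylbenzoate (racemic) | COC12CCC(C(OC)=C1)C(CCC)=C2C(=O)Oc1cc(O)c(C(=O)OCc2ccccc2)c(CCCCC)c1 | intermediate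
10 | benzyl 4-[(2,4-dimethoxy-6-propylbenzoyl)oxy]-2-hydroxy-6-pentylbenzoate | CCCCCc1cc(OC(=O)c2c(CCC)cc(OC)cc2OC)cc(O)c1C(=O)OCc1ccccc1 | intermediate
11 | 4-[(2,4-dimethoxy-6-propylbenzoyl)oxy]-2-hydroxy-6-pentylbenzoic acid (achiral) | CCCCCc1cc(OC(=O)c2c(CCC)cc(OC)cc2OC)cc(O)c1C(=O)O | target

Total step count: 5. Longest linear sequence: 4 steps (3 → 4 → 7 → 10 → 11); step 1 is a one-step side branch that supplies the diene.

Steps most likely to fail

Step 4. Conjugation of 2 to 8 could lag behind thermal degradation of the aryl ynoate, the free salicylate hydroxyl could add to the enol ether diene, or ethylene extrusion from 9 could stall. The fallback would move the benzannulation to a simple ester and join the rings afterwards by acylation. It sets out from 5 (and 2). 5 would be esterified with MeOH and catalytic H2SO4 to methyl hex-2-ynoate F1. F1 and 2, heated as in step 4, would give the cycloadduct methyl 1,5-dimethoxy-3-propylbicyclo[2.2.2]octa-2,5-diene-2-carboxylate F2, and F2 would lose ethylene on further heating to give methyl 2,4-dimethoxy-6-propylbenzoate F3. Saponification of F3 (KOH, DMSO/H2O, 110 °C; then HCl) would give 2,4-dimethoxy-6-propylbenzoic acid F4 (identical with A2). F4 would be activated with TFAA in toluene at rt as 2,4-dimethoxy-6-propylbenzoic trifluoroacetic anhydride F5, and F5 would acylate the free 4-hydroxyl of 4. This is the classical depside esterification for di-ortho-substituted acids and spares the chelated 2-hydroxyl; it comes back to the route at 10.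

Step 3. The nucleophilic catalyst or a phenol could add in a conjugate sense to the activated triple bond, the O-acylisourea could rearrange to the N-acylurea, or acylation could go beyond the 4-hydroxyl. The fallback would use a pre-formed acyl donor with no nucleophilic catalyst present. It sets out from 5, which would be converted with (COCl)2 and catalytic DMF in CH2Cl2 at 0 °C into hex-2-ynoyl chloride F6. F6 would be added to 4 and iPr2NEt (1.05 equiv) in CH2Cl2 at −40 °C, and the sequence comes back to the route at 7.

Step 2. Benzylation could spill over to the 4-hydroxyl, or the β-resorcylic acid could lose CO2 in DMF. The fallback would activate the alcohol instead of alkylating the carboxylate salt. It sets out from 3, which would be treated with benzyl alcohol, PPh3 and DIAD in THF at 0 °C (Mitsunobu esterification, in which at one equivalent only the carboxylic acid is acidic enough to be engaged). It comes back to the route at 4 and makes no new compound.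

Further compounds
F1 | step 4 | methyl hex-2-ynoate | CCCC#CC(=O)OC
F2 | step 4 | methyl 1,5-dimethoxy-3-propylbicyclo[2.2.2]octa-2,5-diene-2-carboxylate (racemic, not isolated) | COC12CCC(C(OC)=C1)C(CCC)=C2C(=O)OC
F3 | step 4 | methyl 2,4-dimethoxy-6-propylbenzoate | CCCc1cc(OC)cc(OC)c1C(=O)OC
F4 | step 4 | 2,4-dimethoxy-6-propylbenzoic acid | CCCc1cc(OC)cc(OC)c1C(=O)O
F5 | step 4 | 2,4-dimethoxy-6-propylbenzoic trifluoroacetic anhydride (not isolated) | CCCc1cc(OC)cc(OC)c1C(=O)OC(=O)C(F)(F)F
F6 | step 3 | hex-2-ynoyl chloride | CCCC#CC(=O)Cl
F0 | step 2 | none | none
A1 | direct plan | 2,4-dimethoxy-6-methylbenzoic acid | Cc1cc(OC)cc(OC)c1C(=O)O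
A2 | direct plan | 2,4-dimethoxy-6-propylbenzoic acid | CCCc1cc(OC)cc(OC)c1C(=O)O
A3 | direct plan | 2,4-dimethoxy-6-propylbenzoyl chloride | CCCc1cc(OC)cc(OC)c1C(=O)Cl
A4 | direct plan | olivetolic acid (2,4-dihydroxy-6-pentylbenzoic acid) | CCCCCc1cc(O)cc(O)c1C(=O)O
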